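The ratio I wanted before planning the next run was target over the rest of the starting material charged, the selectivity of the flask. Wednesday's last reading, at 80.0 min, gave 46% target and 0% free starting material, so that ratio read 0.852, with a scatter of 2 percentage points on the reading.

the same everywhere: starting material 10 mM
- Wednesday's: coupling partner 20 mM (fed, over 4.0 min); capture agent 1 mM; protic impurity 0.20 mM; the very flask that is asked about, followed so far; the fed solution adds 0.25 times the starting volume
- flask: coupling partner 20.0 mM (fed, over 4.0 min); capture agent 1.00 mM; protic impurity 0.200 mM; the fed solution adds 0.25 times the starting volume; time 3.0 h

Wednesday's run (percent of the starting material charged)

| time / min | starting material / % | target / % |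
|---|---|---|
| 6.00 | 49 | 21 |
| 10.0 | 32 | 28 |
| 15.0 | 14 | 38 |
| 25.0 | 5 | 44 |
| 40.0 | 0 | 45 |
| 80.0 | 0 | 46 |

(standard deviation of a reading: 2 percentage points)

- amounts are per litre of the starting volume; all of the dose is in the solution fed
- the reaction counts as stopped when no species that holds the starting material changes by six tenths of a point or more over the second half of the time
- a reading of starting material is of its free form alone

- why nothing more happens at 3.0 h, or that something still does (all of the starting material has reacted / forward and back rates have come level / it is still moving / the coupling partner has run out first)
- part of the starting material gone at 3.0 h
- the target standing at 3.0 h, as a percentage of the starting material charged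
- amount of target if the flask were left three thousand times as long, in percent of the starting material charged

Wednesday's run is the flask asked about, so I had two decisions to make: whether to disturb it, and what to charge next. Target read 45% at 40.0 min and 46% at 80.0 min, a difference within the scatter, so I left the flask untouched until 3.0 h and expected about 46%.

For the next charge I took [coupling partner] as the concentration that sets the order of the loss. My assumption, which one run cannot test, was that the route to target does not contain it and the competing route is first order in it, pseudo-first-order in starting material. The ratio then falls in inverse proportion to the charge of coupling partner, and ratio times charge gave 17.0 mM. I carried this as the crossover charge, the charge of coupling partner at which target and the rest come out equal, with starting material, capture agent, protic impurity, feed time and feed volume held. Wednesday's 20 mM stood above it, so I planned the next charge lower, not higher.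

The forecast said it is still moving, with 94% of the starting material gone at 3.0 h, target at 46%, and 50% after a very long wait: “I guess it still leaks”.

At 3.0 h the flask gave 46.2% target with 100% of the starting material gone, and the answer to why it stopped was this: all of the starting material has reacted. The figure for the very long wait was 46.2%.

starting material + coupling partner → intermediate A (k = 0.0970 L mol⁻¹ s⁻¹); starting material ⇌ intermediate B (K = 0.210, k = 0.00120 s⁻¹); intermediate B → target (k = 0.0170 s⁻¹); coupling partner + intermediate A → side product (k = 0.130 L mol⁻¹ s⁻¹); capture agent + intermediate B → trapped intermediate (k = 0.160 L mol⁻¹ s⁻¹); starting material + protic impurity → quenched substrate (k = 4.00 L mol⁻¹ s⁻¹) Trapped intermediate stood at 0.353%, and capture agent at 96% of its charge. For a neighbour, the same flask with 50 mM of coupling partner, the crossover charge over the sum of itself and that charge gave 25.4% target. That neighbour stood at 27.0% target and 70.8% side product at 3.00 h.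

The numbers in the tables come from a simulation on assumed constants; scatter was added.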